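- You are asked how much J stands in this flask, which has twice the X of the earlier spring run. The steps under discussion are E + G -> J, Q <-> E, X -> G and Q + J -> Z.

in all of them: Q 0.064 M (in portions, 3)

| charge | X | remark | time |
|---|---|---|---|
| spring | 0.064 M | run made earlier; portions every 1.0 min |  |
| autumn | 0.096 M | run made earlier; portions every 1.0 min |  |
| flask | 0.128 M | the portions of Q follow each other after 1.0 min, the first at the start | 3.0 min |

| run | time / s | J / % | Q / % |
|---|---|---|---|
| spring | 10.0 | 0 | 29.7 |
| spring | 15.0 | 0.5 | 28.3 |
| spring | 30.0 | 2.1 | 25.4 |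
| spring | 60.0 | 7.6 | 18.2 |
| spring | 120 | 27.1 | 27.6 |
| autumn | 10.0 | 0 | 30.7 |
| autumn | 15.0 | 0.3 | 29.3 |
| autumn | 30.0 | 2.6 | 25.5 |
| autumn | 60.0 | 11.1 | 18.4 |
| autumn | 120 | 29.7 | 26.8 |

(standard deviation of a reading: 0.5 percentage points)

- percentages count the Q that a species holds: one Z counts as two
- the analysis behind the earlier runs scatters by 0.5 percentage points, standard deviation
- steps under discussion: E + G -> J; Q <-> E; X -> G; Q + J -> Z

* amount of J in percent of the Q charged, at 40 s, 1.5 min and 3.0 min

- Start with Q, which feeds E. In the spring run, Q falls from 29.7 % at 10.0 s to 18.2 % at 60.0 s, with the first portion alone in both readings. Read as a first-order decay, where a fixed fraction goes per unit time, this gives a rate constant of 0.00979 s⁻¹.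
- The autumn run, with more X, gives 0.0102 s⁻¹, about the same, so you carry the spring value to this flask.
- Now count turnovers: the rate constant times the time a portion has stood. One interval between portions is worth 0.588 turnovers, and each interval leaves a fraction 0.556 of what a portion held.
- At 3.0 min in this flask, the first portion has done 1.76 turnovers and the last has done 0.588. By this count, Q stands at 34.5 % of the charge, and 65.5 % has left Q.
- E and Z hold part of that, so your own estimate puts J at 3.0 min somewhere under 65.5 %; this count gives no value for J.
- The forecast, which calls “Q → E is the rate-limiting feed”, puts J at 6 %, 23 % and 45 %. Its last figure lies under that mark.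
- The flask gives 5.99 %, 22.0 % and 50.6 %. The two earlier points lie close to the forecast, and the last stands 5.6 percentage points above it.

    E + G → J (k = 2.90 L mol⁻¹ s⁻¹)
    Q ⇌ E (K = 9.00, k = 0.00990 s⁻¹)
    X → G (k = 0.00540 s⁻¹)
    Q + J → Z (k = 0.0900 L mol⁻¹ s⁻¹)

- The count of 0.588 turnovers per interval puts Q in this flask at 34.5 % at 3.0 min, against 28.9 % found, and in the autumn run at 28.8 % at 120 s, against a reading of 26.8 %, and both stand below the count. At 3.00 min in this flask, with each step taken net, J is still made 3.80 times as fast as it is used up.

The readings are calculated from invented constants.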